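**Retrosynthetic overview**
1. Feature used (labdane numbering): the six carbons of ring B, C5–C10, are substituted like a benzene ring. The quaternary, methyl-bearing C10 lies para to C7, flanked by C5 (ring A side) and C9 (side chain). Ring B is therefore taken from a p-cresol whose oxygen sits on C7 and is deleted later.
2. Key disconnection C1–C10: the C7 phenoxide is alkylated at its para carbon C10 by a C1 tosylate hanging from C5 through C4–C3–C2. This closes ring A, makes C10 quaternary under control of the C3 silyl ether, and turns ring B into a 5,8-dien-7-one.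
3. Precursor: 3,5-dibromo-4-methylphenol, ethylene oxide (C11–C12), methyl isobutyrate (C3, C4, C18, C19) and an allylborane (C2, C1; sets C3). Br then goes on C8 (handle for C17) and Cl on C6 (blocks the competing ortho closure).
4. After the key step: C8–Br becomes CO2Me (C17); H2 and then Li/NH3 place H5 and H9 anti to the C10 methyl; C7–O is removed by Barton–McCombie. C12–C13 comes from a Negishi coupling with methyl (Z)-3-iodobut-2-enoate (13Z), and C17 is oxidised to the aldehyde last.
5. Order of rings: ring B first (bought as the arene), ring A second (step 13).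

Key step: step 13

Remark on the chemistry: the target SMILES is read as the ent-labdane (3R,5S,8S,9R,10S) with equatorial 3-OH (cis to the C10 methyl), equatorial 8-CHO and a 13Z enoate (ester cis to C12); labdane locants are used throughout, TBS = tert-butyldimethylsilyl, TBDPS = tert-butyldiphenylsilyl, Ts = 4-methylbenzenesulfonyl, and alcohols 27–30 are carried as C7 epimers (C7 left open in their SMILES) because C7 ends as CH2.

**Step 1**
Reactants: 1 3,5-dibromo-4-methylphenol
Product: 2 5-(benzyloxy)-1,3-dibromo-2-methylbenzene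
Conditions: BnBr, K2CO3, DMF, rt
Reagents that add atoms: benzyl bromide, BrCc1ccccc1
Why: Williamson ether synthesis; the benzyl ether survives n-BuLi, LiNCy2, DIBAL-H and ozone and is later removed by hydrogenolysis without harm to silyl ethers or the tosylate.

**Step 2**
Reactants: 2 5-(benzyloxy)-1,3-dibromo-2-methylbenzene; 3 ethylene oxide
Product: 5 2-[5-(benzyloxy)-3-bromo-2-methylphenyl]ethan-1-ol, via aryllithium 4 (not isolated)
Conditions: n-BuLi (1.0 equiv), THF, −78 °C; 3 (3 equiv), −78 °C → rt; H2O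
Reagents that add atoms: none
Why: Bromine–lithium exchange followed by SN2 opening of the epoxide; the two bromines of 2 are equivalent and one equivalent of n-BuLi exchanges only one of them, so a single arylethanol carrying C11–C12 should result.

**Step 3**
Reactants: 5 2-[5-(benzyloxy)-3-bromo-2-methylphenyl]ethan-1-ol
Product: 6 {2-[5-(benzyloxy)-3-bromo-2-methylphenyl]ethoxy}(tert-butyl)dimethylsilane
Conditions: TBSCl, imidazole, CH2Cl2, rt
Reagents that add atoms: tert-butyldimethylsilyl chloride, CC(C)(C)[Si](C)(C)Cl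
Why: Routine imidazole-promoted silylation of a primary alcohol, needed because the next step uses a strong amide base.

**Step 4**
Reactants: 6 aryl bromide; 7 methyl isobutyrate
Product: 9 methyl 2-{5-(benzyloxy)-3-[2-(TBSO)ethyl]-2-methylphenyl}-2-methylpropanoate, via lithium enolate 8 (not isolated)
Conditions: Cy2NH, n-BuLi, toluene, 0 °C; 7; then 6, Pd(dba)2 (2 mol %), P(t-Bu)3 (4 mol %), rt → 50 °C
Reagents that add atoms: none
Why: Palladium-catalysed α-arylation of an ester enolate (Buchwald–Hartwig type), in which zerovalent palladium bearing P(t-Bu)3 inserts into a C–Br bond that has only one ortho substituent and reductive elimination from the arylpalladium enolate creates the quaternary benzylic carbon C4.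

**Step 5**
Reactants: 9 α-aryl ester
Product: 10 2-{5-(benzyloxy)-3-[2-(TBSO)ethyl]-2-methylphenyl}-2-methylpropanal
Conditions: DIBAL-H (1.1 equiv), toluene, −78 °C; aqueous Rochelle salt
Reagents that add atoms: none
Why: Partial ester reduction with DIBAL-H; the crowded neopentyl aluminium hemiacetal does not collapse at −78 °C, so the aldehyde appears only on work-up and is not reduced further.

**Step 6**
Reactants: 10 aldehyde; 11 B-allylbis(isopinocampheyl)borane of the (−)-α-pinene series
Product: 13 (3R)-2-{5-(benzyloxy)-3-[2-(TBSO)ethyl]-2-methylphenyl}-2-methylhex-5-en-3-ol, via borinate 12 (not isolated)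
Conditions: 11 (1.3 equiv, pentane solution), Et2O, −100 → −78 °C; then aqueous NaOH, 30% H2O2, 0 °C → rt
Reagents that add atoms: none
Why: Brown asymmetric allylboration through a closed Zimmerman–Traxler chair, in which the isopinocampheyl groups of the (−)-α-pinene series direct the allyl group to the Re face of α-branched aldehydes and so set C3 as R, a reaction type that tolerates α-quaternary aldehydes.

**Step 7**
Reactants: 13 homoallylic alcohol
Product: 14 TBS ether of 13 (3R)
Conditions: TBSOTf, 2,6-lutidine, CH2Cl2, 0 °C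
Reagents that add atoms: tert-butyldimethylsilyl triflate, CC(C)(C)[Si](C)(C)OS(=O)(=O)C(F)(F)F
Why: Silylation with the silyl triflate, which is reactive enough for a neopentyl secondary alcohol, installs the bulky C3 substituent that has to steer step 13.

**Step 8**
Reactants: 14 alkene
Product: 16 (3R)-4-{5-(benzyloxy)-3-[2-(TBSO)ethyl]-2-methylphenyl}-3-(TBSO)-4-methylpentan-1-ol, via aldehyde 15 (not isolated)
Conditions: O3, CH2Cl2–MeOH, −78 °C (stopped when the alkene is consumed); NaBH4, −78 °C → rt
Reagents that add atoms: ozone, [O-][O+]=O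
Why: Ozonolysis (Criegee mechanism) with reductive borohydride work-up removes the terminal carbon and leaves C1 as a primary alcohol, the monosubstituted alkene being consumed by ozone far faster than the aryl ether.

**Step 9**
Reactants: 16 primary alcohol
Product: 17 tosylate of 16
Conditions: TsCl, Et3N, DMAP (cat.), CH2Cl2, 0 °C → rt
Reagents that add atoms: 4-methylbenzenesulfonyl chloride, Cc1ccc(cc1)S(Cl)(=O)=O
Why: Sulfonylation of the only free hydroxyl group turns C1 into the SN2 electrophile of the key step.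

**Step 10**
Reactants: 17 benzyl ether tosylate
Product: 18 (3R)-3-(TBSO)-4-{3-[2-(TBSO)ethyl]-5-hydroxy-2-methylphenyl}-4-methylpentyl 4-methylbenzenesulfonate
Conditions: H2 (1 atm), 10% Pd/C, EtOAc, rt
Reagents that add atoms: none
Why: Hydrogenolysis of the aryl benzyl ether frees the phenol under neutral conditions that leave tosylate and silyl ethers untouched, and it is placed before the halogenations so that no carbon–halogen bond is exposed to H2.

**Step 11**
Reactants: 18 phenol
Product: 19 (3R)-4-{4-bromo-3-[2-(TBSO)ethyl]-5-hydroxy-2-methylphenyl}-3-(TBSO)-4-methylpentyl 4-methylbenzenesulfonate (Br on C8)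
Conditions: NBS (1.0 equiv), i-Pr2NH (10 mol %), CH2Cl2, −40 → 0 °C, dark
Reagents that add atoms: N-bromosuccinimide, O=C1CCC(=O)N1Br
Why: Electrophilic aromatic bromination of a phenol whose para position is blocked by methyl; C8 lies next to a primary alkyl group and C6 next to the tert-alkyl group, so the first halogen should enter C8.

**Step 12**
Reactants: 19 bromophenol
Product: 20 (3R)-3-(TBSO)-4-{4-bromo-5-[2-(TBSO)ethyl]-2-chloro-3-hydroxy-6-methylphenyl}-4-methylpentyl 4-methylbenzenesulfonate (Br on C8; Cl on C6)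
Conditions: NCS (1.1 equiv), i-Pr2NH (10 mol %), toluene, 0 → 40 °C, dark
Reagents that add atoms: N-chlorosuccinimide, O=C1CCC(=O)N1Cl
Why: Electrophilic aromatic chlorination at the only ring C–H left, the N-chloroamine formed from NCS and the amine delivering chlorine ortho to the hydrogen-bonded phenol; chlorine is the smallest halogen that still differs from bromine in palladium chemistry, and substitution beside a flanked tert-alkyl group has its model in the hexasubstituted nitro musks.

**Step 13**
Reactants: 20 bromochlorophenol tosylate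
Product: 22 (4aR,7R)-3-bromo-1-chloro-7-(TBSO)-4-[2-(TBSO)ethyl]-4a,8,8-trimethyl-5,6,7,8-tetrahydronaphthalen-2(4aH)-one (8-bromo-6-chloro-5,8-dien-7-one in labdane locants; C10 methyl cis to the C3 silyloxy group), via potassium phenoxide 21 (not isolated)
Conditions: KOt-Bu (1.00 equiv), t-BuOH–THF, 0.002 M, rt → 80 °C
Reagents that add atoms: none
Why: One equivalent of KOt-Bu converts the acidic dihalophenol into potassium phenoxide 21, whose para carbon C10 attacks C1 from one face of the ring in an intramolecular SN2 reaction, expels tosylate and leaves the C7 oxygen as the carbonyl of a cross-conjugated cyclohexa-2,5-dienone. The closest known reaction type is the Ar2-6 participation of phenoxides, that is, base-induced alkylative dearomatization of a para-substituted phenol by a sulfonate held on the neighbouring ring carbon. Ring A closes in a 6-exo-tet mode (6-(enolendo)-exo-tet in enolate terms, an allowed closure), helped by the gem-dialkyl effect of C4 and by release of the in-plane clash between the C4 methyls and the C10 methyl once C10 becomes tetrahedral. The new stereocentre C10 is controlled by C3: in the chair-like transition state the bulky silyloxy group takes the equatorial site, so C1 reaches the ring face that pushes the methyl into the axial position, 1,4-cis to the C3 oxygen as in the target. Carbon versus oxygen selectivity follows from the meta tether (O-alkylation would need an eight-membered meta-bridged ether), C10 versus C6 selectivity is secured by the chlorine, which denies a C6 adduct its rearomatization and lowers the electron density there, and C8 is out of reach of C1. High dilution, the two halogens flanking the oxygen and the absence of excess base hold back intermolecular ether formation, E2 loss of tosylate and vinylogous elimination of the C12 silyloxy group.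

**Step 14**
Reactants: 22 bromochlorodienone
Product: 23 methyl 1-chloro-7-(TBSO)-4-[2-(TBSO)ethyl]-4a,8,8-trimethyl-2-oxo-2,4a,5,6,7,8-hexahydronaphthalene-3-carboxylate (CO2Me on C8; C3 and C10 as in 22)
Conditions: Pd(OAc)2 (10 mol %), dppf (12 mol %), CO (1–5 bar), NaOAc, MeOH–DMF, 60 °C
Reagents that add atoms: carbon monoxide, [C-]#[O+]; methanol, CO
Why: Palladium-catalysed methoxycarbonylation (Heck carbonylation), in which zerovalent palladium inserts into the electron-poor alkenyl C8–Br bond much faster than into C6–Cl, CO insertion and methanolysis bring in C17, and NaOAc takes up HBr but is too weak to remove the vinylogously acidic C11 protons.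

**Step 15**
Reactants: 23 chlorodienone ester
Product: 24 methyl (3R,5S,10R)-3,12-bis(TBSO)-7-oxo-13,14,15,16-tetranorlabd-8-en-17-oate (H5 trans to the C10 methyl)
Conditions: H2 (1 atm), 10% Pd/C, NaOAc, EtOAc–MeOH, rt
Reagents that add atoms: none
Why: Heterogeneous catalytic hydrogenation with hydrogenolysis of the alkenyl chloride; the flat dienone should meet the catalyst with the face opposite to the C10 methyl and the axial C4 methyl, which places H5 trans to the angular methyl, while the tetrasubstituted C8=C9 bond reacts more slowly and, where it does react from the same face, gives 26 itself.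

**Step 16**
Reactants: 24 enone ester
Product: 26 methyl (3R,5S,8R,9R,10S)-3,12-bis(TBSO)-7-oxo-13,14,15,16-tetranorlabdan-17-oate (H9 trans to the C10 methyl; ester equatorial), via lithium enolate 25 (not isolated)
Conditions: Li (2.5 equiv), NH3(l)–THF, t-BuOH (1 equiv), −78 °C; solid NH4Cl
Reagents that add atoms: none
Why: Dissolving-metal reduction of a doubly activated enone (Birch-type conditions), in which the C9 carbanion of the rigid trans-decalin is protonated axially, anti to the axial C10 methyl, the resulting β-keto ester enolate resists over-reduction, and after the quench the still epimerisable C8 settles with the ester equatorial.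

**Step 17**
Reactants: 26 β-keto ester
Product: 27 methyl (3R,5S,8R,9R,10S)-7-hydroxy-3,12-bis(TBSO)-13,14,15,16-tetranorlabdan-17-oate (C7 epimers)
Conditions: NaBH4, MeOH–THF, 0 °C
Reagents that add atoms: none
Why: Sodium borohydride reduction of the ketone of a β-keto ester; the keto tautomer with the equatorial ester is the one reduced because an axial ester would clash with the C10 methyl, and the configuration at C7 does not matter.

**Step 18**
Reactants: 27 β-hydroxy ester
Product: 28 (3R,5S,8S,9R,10S)-3,12-bis(TBSO)-13,14,15,16-tetranorlabdane-7,17-diol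
Conditions: LiAlH4, THF, 0 °C
Reagents that add atoms: none
Why: Lithium aluminium hydride reduction of the ester brings C17 to the alcohol level before the second, unsaturated ester enters the molecule.

**Step 19**
Reactants: 28 diol
Product: 29 17-O-TBDPS ether of 28 (free 7-OH)
Conditions: TBDPSCl (1.05 equiv), imidazole, CH2Cl2, 0 °C
Reagents that add atoms: tert-butyldiphenylsilyl chloride, CC(C)(C)[Si](Cl)(c1ccccc1)c1ccccc1
Why: Selective silylation, the bulky chlorosilane reacting with the primary C17 hydroxyl much faster than with the flanked secondary C7 hydroxyl; TBDPS is chosen because it survives the acid methanolysis of step 22.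

**Step 20**
Reactants: 29 secondary alcohol
Product: 30 O-(C7) 1H-imidazole-1-carbothioate of 29
Conditions: 1,1'-thiocarbonyldiimidazole, DMAP (cat.), toluene, 90 °C
Reagents that add atoms: 1,1'-thiocarbonyldiimidazole, S=C(n1ccnc1)n1ccnc1
Why: First half of the Barton–McCombie deoxygenation; the neutral reagent avoids an alkoxide that could trigger silyl migration from O17 to O7.

**Step 21**
Reactants: 30 thiocarbonyl derivative
Product: 31 (3R,5S,8S,9R,10S)-3,12-bis(TBSO)-17-(TBDPSO)-13,14,15,16-tetranorlabdane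
Conditions: Bu3SnH, AIBN (cat.), toluene, 110 °C
Reagents that add atoms: none
Why: Barton–McCombie radical deoxygenation, in which the stannyl radical adds to sulfur and the released secondary C7 radical abstracts hydrogen from Bu3SnH without touching any stereocentre.

**Step 22**
Reactants: 31 tris(silyl ether)
Product: 32 (3R,5S,8S,9R,10S)-3-(TBSO)-17-(TBDPSO)-13,14,15,16-tetranorlabdan-12-ol
Conditions: camphorsulfonic acid (10 mol %), MeOH–CH2Cl2, 0 °C
Reagents that add atoms: none
Why: Acid-catalysed methanolysis of silyl ethers is governed by steric access, so the unhindered primary TBS ether at C12 is cleaved while the neopentyl secondary TBS ether at C3 and the TBDPS ether at C17 remain.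

**Step 23**
Reactants: 32 primary alcohol
Product: 33 12-iodide of 32
Conditions: I2, PPh3, imidazole, CH2Cl2, 0 °C → rt
Reagents that add atoms: iodine, II
Why: Appel-type iodination, the alkoxyphosphonium ion being displaced by iodide in an SN2 reaction at the unhindered primary C12.

**Step 24**
Reactants: 34 methyl but-2-ynoate
Product: 35 methyl (Z)-3-iodobut-2-enoate
Conditions: NaI, AcOH, 110 °C
Reagents that add atoms: sodium iodide, [Na+].[I-]
Why: Conjugate hydroiodination of an ynoate, iodide adding to C3 and the proton arriving anti, which gives the Z isomer with iodine cis to the ester.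

**Step 25**
Reactants: 33 primary iodide; 35 methyl (Z)-3-iodobut-2-enoate
Product: 37 methyl (3R,5S,8S,9R,10S,13Z)-3-(TBSO)-17-(TBDPSO)labd-13-en-15-oate, via alkylzinc iodide 36 (not isolated)
Conditions: Zn dust (activated with BrCH2CH2Br and TMSCl), LiCl, THF, 40 °C; then 35, Pd(PPh3)4 (5 mol %), THF, rt → 40 °C
Reagents that add atoms: none
Why: Negishi cross-coupling, in which the alkylzinc reagent tolerates esters and silyl ethers, and oxidative addition of zerovalent palladium into the activated alkenyl iodide and reductive elimination proceed with retention, so that C12 ends cis to the ester (13Z).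

**Step 26**
Reactants: 37 bis(silyl ether)
Product: 38 methyl (3R,5S,8S,9R,10S,13Z)-3,17-dihydroxylabd-13-en-15-oate
Conditions: HF·pyridine, pyridine–THF, 0 °C → rt
Reagents that add atoms: none
Why: Fluoride-driven desilylation under mildly acidic conditions removes both remaining silyl groups without affecting the ester or the alkene geometry.

**Step 27**
Reactants: 38 diol
Product: 39 methyl (3R,5S,8S,9R,10S,13Z)-3-hydroxy-17-oxolabd-13-en-15-oate (target CNP0188570.1)
Conditions: TEMPO (15 mol %), PhI(OAc)2 (1.1 equiv), CH2Cl2, rt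
Reagents that add atoms: none
Why: TEMPO-catalysed oxidation with PhI(OAc)2 as terminal oxidant, the oxoammonium ion oxidising the primary C17 alcohol much faster than the neopentyl secondary C3 alcohol and stopping at the aldehyde, whose equatorial orientation at C8 is also the thermodynamically preferred one.

**Compound list**
1 | 3,5-dibromo-4-methylphenol | Cc1c(Br)cc(O)cc1Br | starting material
2 | 5-(benzyloxy)-1,3-dibromo-2-methylbenzene | Cc1c(Br)cc(OCc2ccccc2)cc1Br | intermediate
3 | ethylene oxide | C1CO1 | starting material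
4 | [5-(benzyloxy)-3-bromo-2-methylphenyl]lithium | [Li]c1cc(OCc2ccccc2)cc(Br)c1C | intermediate
5 | 2-[5-(benzyloxy)-3-bromo-2-methylphenyl]ethan-1-ol | Cc1c(Br)cc(OCc2ccccc2)cc1CCO | intermediate
6 | {2-[5-(benzyloxy)-3-bromo-2-methylphenyl]ethoxy}(tert-butyl)dimethylsilane | Cc1c(Br)cc(OCc2ccccc2)cc1CCO[Si](C)(C)C(C)(C)C | intermediate
7 | methyl isobutyrate | COC(=O)C(C)C | starting material
8 | lithium enolate of methyl isobutyrate | COC(O[Li])=C(C)C | intermediate
9 | methyl 2-{5-(benzyloxy)-3-[2-(TBSO)ethyl]-2-methylphenyl}-2-methylpropanoate | Cc1c(CCO[Si](C)(C)C(C)(C)C)cc(OCc2ccccc2)cc1C(C)(C)C(=O)OC | intermediate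
10 | 2-{5-(benzyloxy)-3-[2-(TBSO)ethyl]-2-methylphenyl}-2-methylpropanal | Cc1c(CCO[Si](C)(C)C(C)(C)C)cc(OCc2ccccc2)cc1C(C)(C)C=O | intermediate
11 | B-allylbis(isopinocampheyl)borane, (−)-α-pinene series (commercial pentane solution) | C=CCB([C@H]1C[C@H]2C[C@@H]([C@@H]1C)C2(C)C)[C@H]1C[C@H]2C[C@@H]([C@@H]1C)C2(C)C | starting material
12 | bis(isopinocampheyl)borinate of alcohol 13 | Cc1c(CCO[Si](C)(C)C(C)(C)C)cc(OCc2ccccc2)cc1C(C)(C)[C@H](OB([C@H]3C[C@H]4C[C@@H]([C@@H]3C)C4(C)C)[C@H]5C[C@H]6C[C@@H]([C@@H]5C)C6(C)C)CC=C | intermediate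
13 | (3R)-2-{5-(benzyloxy)-3-[2-(TBSO)ethyl]-2-methylphenyl}-2-methylhex-5-en-3-ol | Cc1c(CCO[Si](C)(C)C(C)(C)C)cc(OCc2ccccc2)cc1C(C)(C)[C@H](O)CC=C | intermediate
14 | TBS ether of 13 (3R) | Cc1c(CCO[Si](C)(C)C(C)(C)C)cc(OCc2ccccc2)cc1C(C)(C)[C@H](O[Si](C)(C)C(C)(C)C)CC=C | intermediate
15 | (3R)-4-{5-(benzyloxy)-3-[2-(TBSO)ethyl]-2-methylphenyl}-3-(TBSO)-4-methylpentanal | Cc1c(CCO[Si](C)(C)C(C)(C)C)cc(OCc2ccccc2)cc1C(C)(C)[C@H](O[Si](C)(C)C(C)(C)C)CC=O | intermediate
16 | (3R)-4-{5-(benzyloxy)-3-[2-(TBSO)ethyl]-2-methylphenyl}-3-(TBSO)-4-methylpentan-1-ol | Cc1c(CCO[Si](C)(C)C(C)(C)C)cc(OCc2ccccc2)cc1C(C)(C)[C@H](O[Si](C)(C)C(C)(C)C)CCO | intermediate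
17 | tosylate of 16 | Cc1c(CCO[Si](C)(C)C(C)(C)C)cc(OCc2ccccc2)cc1C(C)(C)[C@H](O[Si](C)(C)C(C)(C)C)CCOS(=O)(=O)c3ccc(C)cc3 | intermediate
18 | (3R)-3-(TBSO)-4-{3-[2-(TBSO)ethyl]-5-hydroxy-2-methylphenyl}-4-methylpentyl 4-methylbenzenesulfonate | Cc1c(CCO[Si](C)(C)C(C)(C)C)cc(O)cc1C(C)(C)[C@H](O[Si](C)(C)C(C)(C)C)CCOS(=O)(=O)c2ccc(C)cc2 | intermediate
19 | (3R)-4-{4-bromo-3-[2-(TBSO)ethyl]-5-hydroxy-2-methylphenyl}-3-(TBSO)-4-methylpentyl 4-methylbenzenesulfonate | Cc1c(CCO[Si](C)(C)C(C)(C)C)c(Br)c(O)cc1C(C)(C)[C@H](O[Si](C)(C)C(C)(C)C)CCOS(=O)(=O)c2ccc(C)cc2 | intermediate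
20 | (3R)-3-(TBSO)-4-{4-bromo-5-[2-(TBSO)ethyl]-2-chloro-3-hydroxy-6-methylphenyl}-4-methylpentyl 4-methylbenzenesulfonate | Cc1c(CCO[Si](C)(C)C(C)(C)C)c(Br)c(O)c(Cl)c1C(C)(C)[C@H](O[Si](C)(C)C(C)(C)C)CCOS(=O)(=O)c2ccc(C)cc2 | intermediate
21 | potassium phenoxide of 20 | Cc1c(CCO[Si](C)(C)C(C)(C)C)c(Br)c([O-])c(Cl)c1C(C)(C)[C@H](O[Si](C)(C)C(C)(C)C)CCOS(=O)(=O)c2ccc(C)cc2.[K+] | intermediate
22 | (4aR,7R)-3-bromo-1-chloro-7-(TBSO)-4-[2-(TBSO)ethyl]-4a,8,8-trimethyl-5,6,7,8-tetrahydronaphthalen-2(4aH)-one | CC(C)(C)[Si](C)(C)OCCC1=C(Br)C(=O)C(Cl)=C2C(C)(C)[C@H](O[Si](C)(C)C(C)(C)C)CC[C@@]12C | intermediate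
23 | methyl 1-chloro-7-(TBSO)-4-[2-(TBSO)ethyl]-4a,8,8-trimethyl-2-oxo-2,4a,5,6,7,8-hexahydronaphthalene-3-carboxylate (C3, C10 as in 22) | CC(C)(C)[Si](C)(C)OCCC1=C(C(=O)OC)C(=O)C(Cl)=C2C(C)(C)[C@H](O[Si](C)(C)C(C)(C)C)CC[C@@]12C | intermediate
24 | methyl (3R,5S,10R)-3,12-bis(TBSO)-7-oxo-13,14,15,16-tetranorlabd-8-en-17-oate | CC(C)(C)[Si](C)(C)OCCC1=C(C(=O)OC)C(=O)C[C@@H]2C(C)(C)[C@H](O[Si](C)(C)C(C)(C)C)CC[C@@]12C | intermediate
25 | lithium enolate (C7–OLi, C7=C8) of 26 | CC(C)(C)[Si](C)(C)OCC[C@@H]1C(C(=O)OC)=C(O[Li])C[C@@H]2C(C)(C)[C@H](O[Si](C)(C)C(C)(C)C)CC[C@@]12C | intermediate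
26 | methyl (3R,5S,8R,9R,10S)-3,12-bis(TBSO)-7-oxo-13,14,15,16-tetranorlabdan-17-oate | CC(C)(C)[Si](C)(C)OCC[C@@H]1[C@@H](C(=O)OC)C(=O)C[C@@H]2C(C)(C)[C@H](O[Si](C)(C)C(C)(C)C)CC[C@@]12C | intermediate
27 | methyl (3R,5S,8R,9R,10S)-7-hydroxy-3,12-bis(TBSO)-13,14,15,16-tetranorlabdan-17-oate (C7 epimers) | CC(C)(C)[Si](C)(C)OCC[C@@H]1[C@@H](C(=O)OC)C(O)C[C@@H]2C(C)(C)[C@H](O[Si](C)(C)C(C)(C)C)CC[C@@]12C | intermediate
28 | (3R,5S,8S,9R,10S)-3,12-bis(TBSO)-13,14,15,16-tetranorlabdane-7,17-diol (C7 epimers) | CC(C)(C)[Si](C)(C)OCC[C@@H]1[C@@H](CO)C(O)C[C@@H]2C(C)(C)[C@H](O[Si](C)(C)C(C)(C)C)CC[C@@]12C | intermediate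
29 | 17-O-TBDPS ether of 28 | CC(C)(C)[Si](C)(C)OCC[C@@H]1[C@@H](CO[Si](c3ccccc3)(c4ccccc4)C(C)(C)C)C(O)C[C@@H]2C(C)(C)[C@H](O[Si](C)(C)C(C)(C)C)CC[C@@]12C | intermediate
30 | O-(C7) 1H-imidazole-1-carbothioate of 29 | CC(C)(C)[Si](C)(C)OCC[C@@H]1[C@@H](CO[Si](c3ccccc3)(c4ccccc4)C(C)(C)C)C(OC(=S)n3ccnc3)C[C@@H]2C(C)(C)[C@H](O[Si](C)(C)C(C)(C)C)CC[C@@]12C | intermediate
31 | (3R,5S,8S,9R,10S)-3,12-bis(TBSO)-17-(TBDPSO)-13,14,15,16-tetranorlabdane | CC(C)(C)[Si](C)(C)OCC[C@@H]1[C@@H](CO[Si](c3ccccc3)(c4ccccc4)C(C)(C)C)CC[C@@H]2C(C)(C)[C@H](O[Si](C)(C)C(C)(C)C)CC[C@@]12C | intermediate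
32 | (3R,5S,8S,9R,10S)-3-(TBSO)-17-(TBDPSO)-13,14,15,16-tetranorlabdan-12-ol | OCC[C@@H]1[C@@H](CO[Si](c3ccccc3)(c4ccccc4)C(C)(C)C)CC[C@@H]2C(C)(C)[C@H](O[Si](C)(C)C(C)(C)C)CC[C@@]12C | intermediate
33 | 12-iodide of 32 | ICC[C@@H]1[C@@H](CO[Si](c3ccccc3)(c4ccccc4)C(C)(C)C)CC[C@@H]2C(C)(C)[C@H](O[Si](C)(C)C(C)(C)C)CC[C@@]12C | intermediate
34 | methyl but-2-ynoate | CC#CC(=O)OC | starting material
35 | methyl (Z)-3-iodobut-2-enoate | COC(=O)/C=C(/C)I | intermediate
36 | 12-(iodozincio) derivative from 33 | I[Zn]CC[C@@H]1[C@@H](CO[Si](c3ccccc3)(c4ccccc4)C(C)(C)C)CC[C@@H]2C(C)(C)[C@H](O[Si](C)(C)C(C)(C)C)CC[C@@]12C | intermediate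
37 | methyl (3R,5S,8S,9R,10S,13Z)-3-(TBSO)-17-(TBDPSO)labd-13-en-15-oate | COC(=O)/C=C(/C)CC[C@@H]1[C@@H](CO[Si](c3ccccc3)(c4ccccc4)C(C)(C)C)CC[C@@H]2C(C)(C)[C@H](O[Si](C)(C)C(C)(C)C)CC[C@@]12C | intermediate
38 | methyl (3R,5S,8S,9R,10S,13Z)-3,17-dihydroxylabd-13-en-15-oate | COC(=O)/C=C(/C)CC[C@@H]1[C@@H](CO)CC[C@@H]2C(C)(C)[C@H](O)CC[C@@]12C | intermediate
39 | methyl (3R,5S,8S,9R,10S,13Z)-3-hydroxy-17-oxolabd-13-en-15-oate | COC(=O)/C=C(/C)CC[C@@H]1[C@@H](C=O)CC[C@@H]2C(C)(C)[C@H](O)CC[C@@]12C | target

**Total step count:** 27. **Longest linear sequence:** 26 (steps 1–23 and 25–27, from 1).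

**Steps most likely to fail**

1. **Step 13.**
 - What may go wrong: C-alkylation by the weakly nucleophilic, crowded dihalophenoxide may be so slow that bimolecular ether formation or elimination of the tosylate takes over. The equatorial preference of the C3 silyloxy group may also transmit only partly to C10.
 - Fallback (sets out from 16, returns at 22): the tosylate is not made. Hydrogenolysis of 16 (H2, Pd/C, EtOAc) gives the phenol alcohol F1. NBS gives the C8-bromophenol alcohol F2, and amine-catalysed NCS gives the bromochlorophenol alcohol F3. F3 is then cyclised by Mitsunobu activation (Bu3P, 1,1'-(azodicarbonyl)dipiperidine, toluene, slow addition at high dilution).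
 - Why it may help: the acidic phenol protonates the betaine and the C1 hydroxyl becomes an oxyphosphonium leaving group. The phenoxide ion pair then closes the same C1–C10 bond to 22 without any alkoxide base. This mode of activation is known for dearomatising spirocyclisations of phenols.

2. **Step 12.**
 - What may go wrong: chlorination may be diverted to ipso attack at C10 or to the benzylic positions instead of the crowded C6. Traces of acid may cause loss of the primary silyl ether.
 - Fallback (sets out from 19, returns at 24): the blocking atom is given up. Bromophenol 19 is cyclised as such (KOt-Bu, t-BuOH, high dilution) to the chlorine-free 8-bromo dienone F4. Methoxycarbonylation as in step 14 gives the chlorine-free dienone ester F5. Hydrogenation as in step 15, now without hydrogenolysis, gives 24.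
 - Why it may help: closure at C6 would keep the C4 gem-dimethyl group in the ring plane next to the C10 methyl, whereas closure at C10 removes this clash. Any C6 adduct rearomatises to a phenol that can be extracted with base.

3. **Step 15.**
 - What may go wrong: hydrodechlorination may stall, the C8=C9 bond may migrate or be saturated prematurely, and facial selectivity at C5 on the flat dienone may be poor.
 - Fallback (sets out from 23, returns at 26): the order is reversed and the reductant for C5 is changed. Li (about 5 equiv) in NH3–THF with t-BuOH removes the chlorine and reduces the doubly activated C8=C9 bond first, giving the 5-en-7-one β-keto ester F6. The only remaining alkene, C5=C6, is then reduced by hydrogen-atom transfer (Mn(dpm)3 cat., PhSiH3, t-BuOOH, i-PrOH) to 26.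
 - Why it may help: this radical hydrogenation needs no catalyst surface and is known to favour trans-fused decalones.

**Further compounds**
F1 | step 13 | (3R)-3-(TBSO)-4-{3-[2-(TBSO)ethyl]-5-hydroxy-2-methylphenyl}-4-methylpentan-1-ol | Cc1c(CCO[Si](C)(C)C(C)(C)C)cc(O)cc1C(C)(C)[C@H](O[Si](C)(C)C(C)(C)C)CCO
F2 | step 13 | (3R)-4-{4-bromo-3-[2-(TBSO)ethyl]-5-hydroxy-2-methylphenyl}-3-(TBSO)-4-methylpentan-1-ol | Cc1c(CCO[Si](C)(C)C(C)(C)C)c(Br)c(O)cc1C(C)(C)[C@H](O[Si](C)(C)C(C)(C)C)CCO
F3 | step 13 | (3R)-4-{4-bromo-5-[2-(TBSO)ethyl]-2-chloro-3-hydroxy-6-methylphenyl}-3-(TBSO)-4-methylpentan-1-ol | Cc1c(CCO[Si](C)(C)C(C)(C)C)c(Br)c(O)c(Cl)c1C(C)(C)[C@H](O[Si](C)(C)C(C)(C)C)CCO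
F4 | step 12 | 3-bromo-7-(TBSO)-4-[2-(TBSO)ethyl]-4a,8,8-trimethyl-5,6,7,8-tetrahydronaphthalen-2(4aH)-one (C3, C10 as in 22) | CC(C)(C)[Si](C)(C)OCCC1=C(Br)C(=O)C=C2C(C)(C)[C@H](O[Si](C)(C)C(C)(C)C)CC[C@@]12C
F5 | step 12 | methyl 7-(TBSO)-4-[2-(TBSO)ethyl]-4a,8,8-trimethyl-2-oxo-2,4a,5,6,7,8-hexahydronaphthalene-3-carboxylate (C3, C10 as in 22) | CC(C)(C)[Si](C)(C)OCCC1=C(C(=O)OC)C(=O)C=C2C(C)(C)[C@H](O[Si](C)(C)C(C)(C)C)CC[C@@]12C
F6 | step 15 | methyl (3R,8R,9R,10S)-3,12-bis(TBSO)-7-oxo-13,14,15,16-tetranorlabd-5-en-17-oate | CC(C)(C)[Si](C)(C)OCC[C@@H]1[C@@H](C(=O)OC)C(=O)C=C2C(C)(C)[C@H](O[Si](C)(C)C(C)(C)C)CC[C@@]12C
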